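The constants stand for no real mixture, and the outcome is calculated.

The slowness that counts in this flask is the exchange of D with J: in north its relaxation half-life is 1.64 min, longer than the 0.0805 min of D with Q, and that 0.0805 min is short against 2.5 min.

- south: L 0.050 M; E 0.0750 M; time 2.5 min
- north: L 0.050 M; E 0.0750 M; time 6.0 min

    D ⇌ Q (K1 = 0.36, k1 = 0.038 /s)
    D ⇌ J (K2 = 2.3, k2 = 0.0049 /s)
    L + E → D + X (k3 = 1.7 /M/s)
    L + Q → L.Q (k4 = 0.023 /M/s)
    Q → G (k5 = 0.0032 /s)

- percent here means L units held: one L.Q counts as two
- run time (south): 2.5 min

- which of these there is most of at the end, counted by the L in it, south (J / G / D / Q)
- which of these there is most of at the end, counted by the L in it, north (J / G / D / Q)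
- final amount of the leader among these, as a percentage of the L charged, in south
- final amount of the leader among these, as a percentage of the L charged, in north

So I treat D and Q as one pool, a rapid pre-equilibrium in which D holds 73.5%. I drop L.Q, as its step is slower than the step of L with E.

L is the limiting reagent, charged below E, so [E] falls from 0.0750 M to 0.0250 M. I replace that curve by its mean, 0.0500 M, which gives L a mean lag of 11.8 s. The exact integral gives 12.9 s, so the mean costs me 1.10 s, small against the 150 s of south.

The pool feeds J at 0.00360 /s, J returns at 0.00213 /s, and the pool leaks to G at 8.47 × 10⁻⁴ /s. Their sum is my exchange rate, the constant at which J closes on its plateau: 0.00658 /s. J then climbs as its plateau, 54.7%, times one minus the exponential of rate by time. For G, I take the leak times the average of the pool's start and end.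

My table has two rows:

South, 138 s after the lag: J 32.7%, pool 58.0%, D 42.7%.

North, 348 s after the lag: J 49.2%, pool 31.4%, D 23.1%.

Reading the J column down, J climbs while the pool shrinks. Reading across the south row, D stands above J, so I name D. Across the north row, J stands above D, so I name J.

The forecast names D at 43.1% for south and J at 47.4% for north, saying “D and Q act as one pool”. My J in north stands 1.8 percentage points above its figure, and my D in south 0.42 points below its figure.

South ends with D in front at 43.1%, and north with J at 47.8%. G in north reaches 16.2%. With 0.00658 /s, the part of the climb still open at the end of north is 10.1%. The same flask read at 15 min has that factor down to 0.290%, and J there stands at 46.7%, below its value at the end of north.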